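Retrosynthesis: (1) remove nine O-benzyl groups; (2) cut together the two bonds that join the C3–C2 edge of the dihydrofuran ring to ring A (aryl C3a–C3H2 and O1–C2H); (3) cut the flavan C8–CH(aryl) bond; (4) trace the resulting 3-aryl-1,2-diol to a Sharpless epoxy alcohol.
Enabling feature: C3H2–C2H(O) of the dihydrobenzofuran is a two-carbon edge at vicinal-diol oxidation level, and the C3a/O1 pair of the phloroglucinol ring A is a 1,3-C,O-dinucleophile, so a 1,2-cyclic sulfate and an ortho-lithiated phenoxide can be merged in one flask.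
Forward: protected (+)-epicatechin (flavan rings A and C bought ready-made) is metalated at C8 and opens the epoxy alcohol at its benzylic carbon; the 3,3-diaryl-1,2-diol becomes a cyclic sulfate; the annulation builds the dihydrofuran ring last; hydrogenolysis follows.
Stereochemistry: flavan C2/C3 come from the chiral pool; the diarylmethine comes from SN2 inversion at the (3R)-epoxide carbon; dihydrofuran C2 comes from inversion of the epoxide-derived carbinol in the annulation.

Key step: step 10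

Remark: the flavan half of the target is (2S,3S), i.e. (+)-epicatechin, which is assumed purchasable and is used as the starting material.
Abbreviations in names: Ar = 3,4-bis(benzyloxy)phenyl; Fl = (2S,3S)-3,5,7-tris(benzyloxy)-2-[3,4-bis(benzyloxy)phenyl]chroman-8-yl.

Step 1
Reactants: 1 (+)-epicatechin
Product: 2 (2S,3S)-5,7-bis(benzyloxy)-2-[3,4-bis(benzyloxy)phenyl]chroman-3-ol
Conditions: BnBr (4.4 equiv), K2CO3, DMF, 0 °C to rt
Reagents that add atoms: benzyl bromide, BrCc1ccccc1
Why: Williamson etherification should alkylate the four phenols under carbonate base while the aliphatic 3-OH stays free and no stereocentre is touched.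

Step 2
Reactants: 2 tetra-O-benzyl-(+)-epicatechin
Product: 3 (2S,3S)-3,5,7-tris(benzyloxy)-2-[3,4-bis(benzyloxy)phenyl]chromane
Conditions: NaH, BnBr, DMF, 0 °C to rt
Reagents that add atoms: benzyl bromide, BrCc1ccccc1
Why: Williamson etherification of the secondary alkoxide masks the 3-OH for the later organometallic and sulfurylation steps without touching a stereocentre.

Step 3
Reactants: 3 penta-O-benzyl-(+)-epicatechin
Product: 4 (2S,3S)-3,5,7-tris(benzyloxy)-2-[3,4-bis(benzyloxy)phenyl]-8-bromochromane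
Conditions: NBS (1.0 equiv), CH2Cl2, −78 to 0 °C
Reagents that add atoms: N-bromosuccinimide, O=C1CCC(=O)N1Br
Why: Electrophilic aromatic bromination of perbenzylated flavan-3-ols should occur at C8 of ring A in preference to C6, which fixes the site of the later C–C bond.

Step 4
Reactants: 5 3,4-bis(benzyloxy)benzaldehyde
Product: 6 ethyl (E)-3-[3,4-bis(benzyloxy)phenyl]prop-2-enoate
Conditions: (EtO)2P(O)CH2CO2Et, NaH, THF, 0 °C to rt
Reagents that add atoms: triethyl phosphonoacetate, CCOC(=O)CP(=O)(OCC)OCC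
Why: Horner–Wadsworth–Emmons olefination of an aromatic aldehyde with a stabilised phosphonate should give the (E)-cinnamate.

Step 5
Reactants: 6 ethyl (E)-cinnamate
Product: 7 (E)-3-[3,4-bis(benzyloxy)phenyl]prop-2-en-1-ol
Conditions: i-Bu2AlH (2.2 equiv), CH2Cl2, −78 °C; aq potassium sodium tartrate
Reagents that add atoms: none
Why: 1,2-Reduction of the conjugated ester by the aluminium hydride should give the allylic alcohol and leave the alkene geometry intact.

Step 6
Reactants: 7 (E)-allylic alcohol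
Product: 8 [(2R,3R)-3-[3,4-bis(benzyloxy)phenyl]oxiran-2-yl]methanol
Conditions: Ti(OiPr)4 (10 mol%), D-(−)-diisopropyl tartrate (12 mol%), t-BuOOH, 4 Å MS, CH2Cl2, −20 °C; non-acidic work-up
Reagents that add atoms: tert-butyl hydroperoxide, CC(C)(C)OO
Why: Sharpless asymmetric epoxidation with the D-(−)-tartrate titanium catalyst should deliver oxygen to one face of the (E)-allylic alcohol and set both epoxide carbons as (2R,3R).

Step 7
Reactants: 4 8-bromo-penta-O-benzyl-(+)-epicatechin; 8 (2R,3R)-epoxy alcohol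
Product: 12 (2S,3R)-3-Ar-3-Fl-propane-1,2-diol, via aryllithium 9 (not isolated), via arylmagnesium bromide 10 (not isolated), via lithium epoxy alkoxide 11 (not isolated)
Conditions: 4, n-BuLi (1.05 equiv), THF, −78 °C; MgBr2·OEt2 (1.1 equiv), −78 to −30 °C; CuI (10 mol%); then 11 [from 8, n-BuLi (1.0 equiv), THF, −78 °C], −30 to 0 °C; aq NH4Cl
Reagents that add atoms: none
Why: Bromine–lithium exchange and transmetalation give an aryl Grignard reagent that, under CuI catalysis, should open the trans-3-arylglycidol alkoxide at its benzylic C3 by SN2 with inversion (copper-catalysed Grignard opening of arylglycidols), so the diarylmethine is set as (R) while the untouched carbinol carbon becomes (S) only by change of CIP priorities.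

Step 8
Reactants: 12 (2S,3R)-diol
Product: 14 (4S)-4-[(R)-Ar(Fl)methyl]-1,3,2-dioxathiolane 2,2-dioxide, via cyclic sulfite 13 (not isolated)
Conditions: SOCl2, Et3N, CH2Cl2, 0 °C; then RuCl3·3H2O (1 mol%), NaIO4, MeCN/CH2Cl2/H2O, 0 °C, short contact time
Reagents that add atoms: thionyl chloride, O=S(Cl)Cl; sodium periodate, [Na+].[O-]I(=O)(=O)=O
Why: Gao–Sharpless cyclic sulfate synthesis should close the diol to the cyclic sulfite and oxidise it at sulfur with catalytic RuO4, with no bond to either carbon stereocentre being broken.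

Step 9
Reactants: 15 3,5-bis(benzyloxy)phenol
Product: 16 2-bromo-3,5-bis(benzyloxy)phenol
Conditions: NBS (1.0 equiv), i-Pr2NH (10 mol%), CH2Cl2, −78 to 0 °C
Reagents that add atoms: N-bromosuccinimide, O=C1CCC(=O)N1Br
Why: Amine-catalysed NBS bromination of phenols is ortho-selective (an N-bromoamine hydrogen-bonded to the OH delivers bromine), and C2 is also less hindered than C4 between the two benzyloxy groups.

Step 10
Reactants: 16 2-bromo-3,5-bis(benzyloxy)phenol; 14 cyclic sulfate
Product: 19 (2S)-4,6-bis(benzyloxy)-2-[(R)-Ar(Fl)methyl]-2,3-dihydro-1-benzofuran, via dilithio phenoxide 17 (not isolated), via lithium alkyl sulfate 18 (not isolated)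
Conditions: 16, n-BuLi (1.0 equiv) then t-BuLi (2.0 equiv), THF, −78 °C; 14 in THF, −78 to 0 °C; then DMPU, 60 °C
Reagents that add atoms: none
Why: Proposed new method: O-deprotonation and bromine–lithium exchange turn 16 into the C,O-dianion 17, whose aryl carbon opens the cyclic sulfate 14 at its unhindered CH2 carbon (SN2, C–C bond) and leaves the neighbouring CH oxygen as a lithium alkyl sulfate (18), which the ortho phenoxide then displaces on warming with loss of Li2SO4 (O–C bond). The closest known reaction types are the tandem double displacement of 1,2-cyclic sulfates by dinucleophiles (malonate to cyclopropanes, catecholate to benzodioxanes) and the opening of epoxides by ortho-lithiated phenoxides followed by a separate cyclodehydration. The dihydrofuran ring closes in the 5-exo-tet mode. The only new stereocentre, C2 of the dihydrobenzofuran, should arise by inversion of the (4S)-carbinol carbon of 14, so it is controlled by the epoxidation that set that carbon, and the adjacent diarylmethine is not touched. The step needs carbon-before-oxygen and primary-before-secondary alkylation and substitution in preference to elimination or aryl participation: the aryllithium is by far the stronger nucleophile, the CH2 terminus is the only unhindered electrophilic site, and a monoanionic sulfate in a non-ionising medium ionises poorly yet is an adequate leaving group for an intramolecular phenoxide.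

Step 11
Reactants: 19 nona-O-benzyl ether of the target
Product: 20 (2S,3S)-2-(3,4-dihydroxyphenyl)-8-[(R)-(3,4-dihydroxyphenyl)[(2S)-4,6-dihydroxy-2,3-dihydro-1-benzofuran-2-yl]methyl]chromane-3,5,7-triol
Conditions: H2 (1 atm), Pd(OH)2/C, THF/MeOH, rt
Reagents that add atoms: none
Why: Hydrogenolysis should remove all nine benzyl ethers; the dihydrofuran C–O bond is not benzylic, and benzylated flavan-3-ols are routinely deprotected this way without ring cleavage.

Compound list
1 | (+)-epicatechin, (2S,3S)-2-(3,4-dihydroxyphenyl)chromane-3,5,7-triol | Oc1cc(O)c2c(c1)O[C@@H](c1ccc(O)c(O)c1)[C@@H](O)C2 | starting material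
2 | (2S,3S)-5,7-bis(benzyloxy)-2-[3,4-bis(benzyloxy)phenyl]chroman-3-ol | c1c(OCc2ccccc2)cc(OCc2ccccc2)c2c1O[C@@H](c1ccc(OCc3ccccc3)c(OCc3ccccc3)c1)[C@@H](O)C2 | intermediate
3 | (2S,3S)-3,5,7-tris(benzyloxy)-2-[3,4-bis(benzyloxy)phenyl]chromane | c1c(OCc2ccccc2)cc(OCc2ccccc2)c2c1O[C@@H](c1ccc(OCc3ccccc3)c(OCc3ccccc3)c1)[C@@H](OCc1ccccc1)C2 | intermediate
4 | (2S,3S)-3,5,7-tris(benzyloxy)-2-[3,4-bis(benzyloxy)phenyl]-8-bromochromane | Brc1c(OCc2ccccc2)cc(OCc2ccccc2)c2c1O[C@@H](c1ccc(OCc3ccccc3)c(OCc3ccccc3)c1)[C@@H](OCc1ccccc1)C2 | intermediate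
5 | 3,4-bis(benzyloxy)benzaldehyde | O=Cc1ccc(OCc2ccccc2)c(OCc2ccccc2)c1 | starting material
6 | ethyl (E)-3-[3,4-bis(benzyloxy)phenyl]prop-2-enoate | CCOC(=O)/C=C/c1ccc(OCc2ccccc2)c(OCc2ccccc2)c1 | intermediate
7 | (E)-3-[3,4-bis(benzyloxy)phenyl]prop-2-en-1-ol | OC/C=C/c1ccc(OCc2ccccc2)c(OCc2ccccc2)c1 | intermediate
8 | [(2R,3R)-3-[3,4-bis(benzyloxy)phenyl]oxiran-2-yl]methanol | OC[C@H]1O[C@@H]1c1ccc(OCc2ccccc2)c(OCc2ccccc2)c1 | intermediate
9 | 8-lithio derivative of 3 (aryllithium, Fl–Li) | [Li]c1c(OCc2ccccc2)cc(OCc2ccccc2)c2c1O[C@@H](c1ccc(OCc3ccccc3)c(OCc3ccccc3)c1)[C@@H](OCc1ccccc1)C2 | intermediate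
10 | 8-(bromomagnesio) derivative of 3 (Fl–MgBr) | Br[Mg]c1c(OCc2ccccc2)cc(OCc2ccccc2)c2c1O[C@@H](c1ccc(OCc3ccccc3)c(OCc3ccccc3)c1)[C@@H](OCc1ccccc1)C2 | intermediate
11 | lithium alkoxide of epoxy alcohol 8 | [Li]OC[C@H]1O[C@@H]1c1ccc(OCc2ccccc2)c(OCc2ccccc2)c1 | intermediate
12 | (2S,3R)-3-Ar-3-Fl-propane-1,2-diol | O[C@@H]([C@H](c1ccc(OCc2ccccc2)c(OCc2ccccc2)c1)c1c(OCc2ccccc2)cc(OCc2ccccc2)c2c1O[C@@H](c1ccc(OCc3ccccc3)c(OCc3ccccc3)c1)[C@@H](OCc1ccccc1)C2)CO | intermediate
13 | (4S)-4-[(R)-Ar(Fl)methyl]-1,3,2-dioxathiolane 2-oxide (both sulfur epimers) | O=S5OC[C@H]([C@H](c1ccc(OCc2ccccc2)c(OCc2ccccc2)c1)c1c(OCc2ccccc2)cc(OCc2ccccc2)c2c1O[C@@H](c1ccc(OCc3ccccc3)c(OCc3ccccc3)c1)[C@@H](OCc1ccccc1)C2)O5 | intermediate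
14 | (4S)-4-[(R)-Ar(Fl)methyl]-1,3,2-dioxathiolane 2,2-dioxide | O=S5(=O)OC[C@H]([C@H](c1ccc(OCc2ccccc2)c(OCc2ccccc2)c1)c1c(OCc2ccccc2)cc(OCc2ccccc2)c2c1O[C@@H](c1ccc(OCc3ccccc3)c(OCc3ccccc3)c1)[C@@H](OCc1ccccc1)C2)O5 | intermediate
15 | 3,5-bis(benzyloxy)phenol | Oc1cc(OCc2ccccc2)cc(OCc2ccccc2)c1 | starting material
16 | 2-bromo-3,5-bis(benzyloxy)phenol | Oc1cc(OCc2ccccc2)cc(OCc2ccccc2)c1Br | intermediate
17 | lithium 3,5-bis(benzyloxy)-2-lithiophenoxide | [Li]Oc1cc(OCc2ccccc2)cc(OCc2ccccc2)c1[Li] | intermediate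
18 | dilithium 3,5-bis(benzyloxy)-2-[(2R,3R)-3-Ar-3-Fl-2-(sulfonatooxy)propyl]phenoxide | [Li]Oc1cc(OCc2ccccc2)cc(OCc2ccccc2)c1C[C@@H](OS(=O)(=O)O[Li])[C@H](c1ccc(OCc2ccccc2)c(OCc2ccccc2)c1)c1c(OCc2ccccc2)cc(OCc2ccccc2)c2c1O[C@@H](c1ccc(OCc3ccccc3)c(OCc3ccccc3)c1)[C@@H](OCc1ccccc1)C2 | intermediate
19 | (2S)-4,6-bis(benzyloxy)-2-[(R)-Ar(Fl)methyl]-2,3-dihydro-1-benzofuran | c1ccccc1COc1cc(OCc2ccccc2)c2c(c1)O[C@H]([C@H](c1ccc(OCc3ccccc3)c(OCc3ccccc3)c1)c1c(OCc3ccccc3)cc(OCc3ccccc3)c3c1O[C@@H](c1ccc(OCc4ccccc4)c(OCc4ccccc4)c1)[C@@H](OCc1ccccc1)C3)C2 | intermediate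
20 | (2S,3S)-2-(3,4-dihydroxyphenyl)-8-[(R)-(3,4-dihydroxyphenyl)[(2S)-4,6-dihydroxy-2,3-dihydro-1-benzofuran-2-yl]methyl]chromane-3,5,7-triol | Oc1cc(O)c2c(c1)O[C@H]([C@H](c1ccc(O)c(O)c1)c1c(O)cc(O)c3c1O[C@@H](c1ccc(O)c(O)c1)[C@@H](O)C3)C2 | target

Total step count: 11. Longest linear sequence: 7 steps (steps 1, 2, 3, 7, 8, 10, 11; the branch through steps 4, 5, 6 is equally long).

Steps most likely to fail

Step 10. The aryllithium may attack sulfur instead of carbon. The secondary sulfate may also undergo elimination towards the doubly benzylic hydrogen, or 1,2-aryl participation by the electron-rich rings, instead of SN2 closure. Either would erode the C2 configuration or rearrange the skeleton. The fallback sets out from 12 and comes back at 19. Selective sulfonylation of the primary hydroxyl (TsCl, Et3N, Bu2SnO cat., CH2Cl2) should give the primary tosylate F1. K2CO3 in MeOH should close it to the terminal (S)-epoxide F2 with retention at the carbinol carbon. The dianion 17, made from 16 as in step 10, should open F2 at CH2 in the presence of BF3·OEt2 at −78 °C to give the 2-(2-hydroxyalkyl)phenol F3. Mitsunobu cyclodehydration (PPh3, DIAD, THF) should then close the dihydrofuran ring with inversion to give 19. If step 10 stalls after the C–C bond has formed, acidic hydrolysis of the sulfate monoester would also lead to this alcohol.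

Step 7. The electron-rich epoxide may ionise under the magnesium salts, causing loss of SN2 stereospecificity or Meinwald rearrangement. Transfer of the hindered di-ortho-alkoxy aryl group may also be slow, or the nucleophile may attack C2. The fallback sets out from 3 and 8 and comes back at 12. The unbrominated flavan 3 is used as the arene nucleophile in a Lewis-acid-catalysed Friedel–Crafts opening of 8 at its benzylic carbon (BF3·OEt2 cat. or Sc(OTf)3, CH2Cl2, −78 °C). C8 is the most reactive free position of ring A, and anti-opening should give 12 directly. Step 3 then becomes unnecessary.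

Step 8. RuO4 may over-oxidise the electron-rich benzyloxyarene rings or the benzylic CH2 groups during the sulfite-to-sulfate oxidation. The fallback sets out from 12 and comes back at 14 without any oxidant. NaH and 1,1'-sulfonyldiimidazole in THF at 0 °C should sulfonylate the primary alkoxide to the imidazole-1-sulfonate F4. The neighbouring secondary alkoxide then closes F4 to 14 with loss of imidazole.

Further compounds
F1 | step 10 | (2S,3R)-3-Ar-3-Fl-2-hydroxypropyl 4-methylbenzenesulfonate | O[C@@H]([C@H](c1ccc(OCc2ccccc2)c(OCc2ccccc2)c1)c1c(OCc2ccccc2)cc(OCc2ccccc2)c2c1O[C@@H](c1ccc(OCc3ccccc3)c(OCc3ccccc3)c1)[C@@H](OCc1ccccc1)C2)COS(=O)(=O)c1ccc(C)cc1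
F2 | step 10 | (2S)-2-[(R)-Ar(Fl)methyl]oxirane | C5O[C@H]5[C@H](c1ccc(OCc2ccccc2)c(OCc2ccccc2)c1)c1c(OCc2ccccc2)cc(OCc2ccccc2)c2c1O[C@@H](c1ccc(OCc3ccccc3)c(OCc3ccccc3)c1)[C@@H](OCc1ccccc1)C2
F3 | step 10 | (2R,3R)-1-[2,4-bis(benzyloxy)-6-hydroxyphenyl]-3-Ar-3-Fl-propan-2-ol | Oc1cc(OCc2ccccc2)cc(OCc2ccccc2)c1C[C@@H](O)[C@H](c1ccc(OCc2ccccc2)c(OCc2ccccc2)c1)c1c(OCc2ccccc2)cc(OCc2ccccc2)c2c1O[C@@H](c1ccc(OCc3ccccc3)c(OCc3ccccc3)c1)[C@@H](OCc1ccccc1)C2
F0 | step 7 | none | none
F4 | step 8 | (2S,3R)-3-Ar-3-Fl-2-hydroxypropyl imidazole-1-sulfonate | O[C@@H]([C@H](c1ccc(OCc2ccccc2)c(OCc2ccccc2)c1)c1c(OCc2ccccc2)cc(OCc2ccccc2)c2c1O[C@@H](c1ccc(OCc3ccccc3)c(OCc3ccccc3)c1)[C@@H](OCc1ccccc1)C2)COS(=O)(=O)n1ccnc1
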